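**Plan**

Retrosynthesis cuts, in this order, the C6–vinyl bond (Heck), the O1–C2 bond of the dioxane ring (quinone methide closure), the C2–aryl bond (aryl Grignard plus aldehyde) and the O4–C3 bond (Mitsunobu etherification).
Enabling feature: in the 1,4-benzodioxane (O1, C2 carrying the guaiacyl ring, C3 carrying the CH2OH carbon C9, O4, ring A C4a to C8a) C2 is benzylic and para to the guaiacyl hydroxyl, so it ionises to a para-quinone methide and O1–C2 can form and break reversibly beside an untouched C3.
Forward: the C9–C3 unit comes from methyl (S)-glycerate acetonide; O4–C3 is made first, then C2–aryl, then all protecting groups are removed without acid, then the only ring closure (O1–C2) follows, and the acrylic acid chain is attached last.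
Stereochemistry: C3 comes from the chiral pool and is inverted once (S to R) by SN2 in the Mitsunobu step; C2 is set trans to C3 under thermodynamic control in the ring closure; the E alkene comes from the Heck reaction.

Key step: step 10

Remark on the chemistry: benzodioxane positions are numbered O1, C2 (aryl), C3 (CH2OH), O4, C4a, C5 to C8, C8a, so bromine and later the acrylic acid sit on C6, para to O1. The open-chain intermediates are carried as mixtures of epimers at the benzylic carbinol, because that center is reset in the ring closure. The chiral building block is taken to be the commercial (S)-glycerate acetonide, and a silyl/allyl protecting set is used so that the open precursor can be isolated before any acid is applied.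

**Route**

Step 1
Reactants: 1 5-bromo-2-hydroxybenzaldehyde (5-bromosalicylaldehyde)
Product: 2 2-(allyloxy)-5-bromobenzaldehyde
Conditions: allyl bromide, K2CO3, DMF, rt
Reagents that add atoms: allyl bromide, C=CCBr
Why: Williamson etherification of the acidic ortho-formyl phenoxide by SN2 on the allylic bromide masks the oxygen that becomes O1 with a group that can later be removed under neutral conditions.

Step 2
Reactants: 2 2-(allyloxy)-5-bromobenzaldehyde
Product: 4 2-(allyloxy)-5-bromophenol, via aryl formate 3 (not isolated)
Conditions: mCPBA, CH2Cl2, 0 °C to rt; then Et3N (cat.), MeOH, rt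
Reagents that add atoms: mCPBA (3-chloroperoxybenzoic acid), OOC(=O)c1cccc(Cl)c1
Why: Baeyer–Villiger oxidation of the electron-rich ortho-alkoxybenzaldehyde proceeds with aryl migration to the formate, which amine-catalysed methanolysis cleaves, so the new hydroxyl (the future O4) is fixed meta to bromine, while the electron-poor terminal allyl alkene is epoxidised far more slowly by the peracid.

Step 3
Reactants: 5 4-bromo-2-methoxyphenol
Product: 6 (4-bromo-2-methoxyphenoxy)(tert-butyl)dimethylsilane
Conditions: TBSCl, imidazole, DMF, rt
Reagents that add atoms: tert-butyldimethylsilyl chloride, CC(C)(C)[Si](C)(C)Cl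
Why: Imidazole-promoted silylation of the phenol gives an aryl silyl ether that tolerates Grignard formation and is later removed by fluoride.

Step 4
Reactants: 7 methyl (4S)-2,2-dimethyl-1,3-dioxolane-4-carboxylate
Product: 8 methyl (2S)-2,3-dihydroxypropanoate
Conditions: Amberlyst 15 (H+ form), MeOH, rt
Reagents that add atoms: none
Why: Acid-catalysed transketalisation with methanol releases the 1,2-diol without touching the stereocenter, and the methyl ester can only transesterify to itself in this solvent.

Step 5
Reactants: 8 methyl (2S)-2,3-dihydroxypropanoate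
Product: 9 methyl (2S)-3-[(tert-butyldiphenylsilyl)oxy]-2-hydroxypropanoate
Conditions: TBDPSCl, imidazole, DMF, 0 °C
Reagents that add atoms: tert-butyldiphenylsilyl chloride, CC(C)(C)[Si](Cl)(c1ccccc1)c1ccccc1
Why: Regioselective silylation, in which the bulky silyl chloride reacts at the primary hydroxyl much faster than at the secondary one next to the ester; this silyl group is also too hindered to migrate to the neighbouring hydroxyl during the next step.

Step 6
Reactants: 9 methyl (2S)-3-[(tert-butyldiphenylsilyl)oxy]-2-hydroxypropanoate and 4 2-(allyloxy)-5-bromophenol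
Product: 10 methyl (2R)-2-[2-(allyloxy)-5-bromophenoxy]-3-[(tert-butyldiphenylsilyl)oxy]propanoate
Conditions: PPh3, DIAD, THF, 0 °C to rt
Reagents that add atoms: none
Why: Mitsunobu etherification, in which the phenol (pKa about 10) displaces the alkoxyphosphonium of the α-hydroxy ester by SN2, forming the O4–C3 bond with inversion and thereby setting C3 as R.

Step 7
Reactants: 10 methyl (2R)-2-[2-(allyloxy)-5-bromophenoxy]-3-[(tert-butyldiphenylsilyl)oxy]propanoate
Product: 11 (2R)-2-[2-(allyloxy)-5-bromophenoxy]-3-[(tert-butyldiphenylsilyl)oxy]propanal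
Conditions: i-Bu2AlH (1.1 equiv), CH2Cl2, −78 °C; MeOH, then aq potassium sodium tartrate
Reagents that add atoms: none
Why: Partial ester reduction with i-Bu2AlH stops at the aldehyde because the tetrahedral aluminium hemiacetal, chelated by the α-aryloxy oxygen, persists at −78 °C until the quench; the aldehyde is used at once to protect the α-stereocenter.

Step 8
Reactants: 11 (2R)-2-[2-(allyloxy)-5-bromophenoxy]-3-[(tert-butyldiphenylsilyl)oxy]propanal and 6 (4-bromo-2-methoxyphenoxy)(tert-butyl)dimethylsilane
Product: 13 (1RS,2R)-2-[2-(allyloxy)-5-bromophenoxy]-1-{4-[(tert-butyldimethylsilyl)oxy]-3-methoxyphenyl}-3-[(tert-butyldiphenylsilyl)oxy]propan-1-ol, via arylmagnesium bromide 12 (not isolated)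
Conditions: 6, Mg, I2 (cat.), THF, 40 °C; then 11, THF, −78 to 0 °C; H2O
Reagents that add atoms: none
Why: Grignard addition of the aryl nucleophile to the aldehyde forms the C2–aryl bond; the carbinol center forms without control (Felkin–Anh and chelation paths compete), which is acceptable because step 10 erases it, and an arylmagnesium reagent does not exchange with the aryl bromide of 11.

Step 9
Reactants: 13 (1RS,2R)-2-[2-(allyloxy)-5-bromophenoxy]-1-{4-[(tert-butyldimethylsilyl)oxy]-3-methoxyphenyl}-3-[(tert-butyldiphenylsilyl)oxy]propan-1-ol
Product: 15 (1RS,2R)-2-(5-bromo-2-hydroxyphenoxy)-1-(4-hydroxy-3-methoxyphenyl)propane-1,3-diol, via silylated ring A phenol 14 (not isolated)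
Conditions: Pd(PPh3)4 (5 mol%), morpholine, THF, rt; then Bu4NF, AcOH, THF, rt
Reagents that add atoms: none
Why: Tsuji–Trost-type deallylation (zerovalent palladium ionises the allyl aryl ether and morpholine traps the allyl fragment, at a temperature at which the aryl bromide should not undergo oxidative addition) followed by acetic acid-buffered fluoride desilylation removes all three protecting groups without acid, so the acid-sensitive benzylic alcohol is delivered intact.

Step 10
Reactants: 15 (1RS,2R)-2-(5-bromo-2-hydroxyphenoxy)-1-(4-hydroxy-3-methoxyphenyl)propane-1,3-diol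
Product: 17 (2R,3R)-6-bromo-2-(4-hydroxy-3-methoxyphenyl)-3-(hydroxymethyl)-2,3-dihydro-1,4-benzodioxine (trans), via quinone methide 16 (not isolated)
Conditions: TsOH·H2O (0.2 equiv), MeCN (0.01 M), rt to 40 °C
Reagents that add atoms: none
Why: Protonation of the benzylic hydroxyl and loss of water, assisted by the para-hydroxyl of the guaiacyl ring, should give the para-quinone methide 16 from either carbinol epimer; the closest known reaction type is the intramolecular oxa-conjugate addition of a phenol to a para-quinone methide generated from a para-hydroxybenzylic alcohol. The ring A hydroxyl para to bromine then adds to the exocyclic methide carbon in a 6-exo-trig closure that forms O1–C2, completes the dioxane ring and rearomatises the guaiacyl ring. C2 is the only new stereocenter and is set under thermodynamic control with C3 as the controlling element: the para-hydroxybenzylic C2–O1 bond re-ionises under the same acid, so both epimers of 15 and any cis product should drain into the trans isomer, in which the aryl and hydroxymethyl groups are both pseudo-equatorial on the half-chair. The step needs chemoselective O-attack by the ring A phenol, which the substrate secures because this is the only nucleophile that reaches the methide carbon through a six-membered transition state (the C9 hydroxyl could only give an oxetane, and the ring A carbon para to the phenol is blocked by bromine), while high dilution suppresses intermolecular arylation. C3 takes no part as long as the acid is mild enough to avoid proton loss from the quinone methide, so its R configuration from step 6 is retained.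

Step 11
Reactants: 17 (2R,3R)-6-bromo-2-(4-hydroxy-3-methoxyphenyl)-3-(hydroxymethyl)-2,3-dihydro-1,4-benzodioxine and 18 acrylic acid
Product: 19 (E)-3-[(2R,3R)-2-(4-hydroxy-3-methoxyphenyl)-3-(hydroxymethyl)-2,3-dihydro-1,4-benzodioxin-6-yl]prop-2-enoic acid
Conditions: Pd(OAc)2 (5 mol%), P(o-tol)3 (15 mol%), Et3N, DMF, 90 °C; then dilute aq HCl
Reagents that add atoms: none
Why: Mizoroki–Heck reaction, in which oxidative addition of the aryl bromide, syn carbopalladation of the acrylate and syn β-hydride elimination give the E cinnamic acid directly, with the free hydroxyls tolerated.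

**Compound list**

1 | 5-bromo-2-hydroxybenzaldehyde (5-bromosalicylaldehyde) | O=Cc1cc(Br)ccc1O | starting material
2 | 2-(allyloxy)-5-bromobenzaldehyde | O=Cc1cc(Br)ccc1OCC=C | intermediate
3 | 2-(allyloxy)-5-bromophenyl formate (not isolated) | O=COc1cc(Br)ccc1OCC=C | intermediate
4 | 2-(allyloxy)-5-bromophenol | Oc1cc(Br)ccc1OCC=C | intermediate
5 | 4-bromo-2-methoxyphenol | COc1cc(Br)ccc1O | starting material
6 | (4-bromo-2-methoxyphenoxy)(tert-butyl)dimethylsilane | COc1cc(Br)ccc1O[Si](C)(C)C(C)(C)C | intermediate
7 | methyl (4S)-2,2-dimethyl-1,3-dioxolane-4-carboxylate | COC(=O)[C@@H]1COC(C)(C)O1 | starting material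
8 | methyl (2S)-2,3-dihydroxypropanoate | COC(=O)[C@@H](O)CO | intermediate
9 | methyl (2S)-3-[(tert-butyldiphenylsilyl)oxy]-2-hydroxypropanoate | COC(=O)[C@@H](O)CO[Si](c1ccccc1)(c1ccccc1)C(C)(C)C | intermediate
10 | methyl (2R)-2-[2-(allyloxy)-5-bromophenoxy]-3-[(tert-butyldiphenylsilyl)oxy]propanoate | COC(=O)[C@H](Oc1cc(Br)ccc1OCC=C)CO[Si](c1ccccc1)(c1ccccc1)C(C)(C)C | intermediate
11 | (2R)-2-[2-(allyloxy)-5-bromophenoxy]-3-[(tert-butyldiphenylsilyl)oxy]propanal | O=C[C@H](Oc1cc(Br)ccc1OCC=C)CO[Si](c1ccccc1)(c1ccccc1)C(C)(C)C | intermediate
12 | {4-[(tert-butyldimethylsilyl)oxy]-3-methoxyphenyl}magnesium bromide (not isolated) | COc1cc([Mg]Br)ccc1O[Si](C)(C)C(C)(C)C | intermediate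
13 | (1RS,2R)-2-[2-(allyloxy)-5-bromophenoxy]-1-{4-[(tert-butyldimethylsilyl)oxy]-3-methoxyphenyl}-3-[(tert-butyldiphenylsilyl)oxy]propan-1-ol, epimer mixture at C1 | COc1cc(C(O)[C@@H](CO[Si](c2ccccc2)(c2ccccc2)C(C)(C)C)Oc2cc(Br)ccc2OCC=C)ccc1O[Si](C)(C)C(C)(C)C | intermediate
14 | (1RS,2R)-2-(5-bromo-2-hydroxyphenoxy)-1-{4-[(tert-butyldimethylsilyl)oxy]-3-methoxyphenyl}-3-[(tert-butyldiphenylsilyl)oxy]propan-1-ol (not isolated) | COc1cc(C(O)[C@@H](CO[Si](c2ccccc2)(c2ccccc2)C(C)(C)C)Oc2cc(Br)ccc2O)ccc1O[Si](C)(C)C(C)(C)C | intermediate
15 | (1RS,2R)-2-(5-bromo-2-hydroxyphenoxy)-1-(4-hydroxy-3-methoxyphenyl)propane-1,3-diol, epimer mixture at C1 | COc1cc(C(O)[C@@H](CO)Oc2cc(Br)ccc2O)ccc1O | intermediate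
16 | 4-[(2S)-2-(5-bromo-2-hydroxyphenoxy)-3-hydroxypropylidene]-2-methoxycyclohexa-2,5-dien-1-one, alkene geometry undefined (not isolated) | COC1=CC(=C[C@@H](CO)Oc2cc(Br)ccc2O)C=CC1=O | intermediate
17 | (2R,3R)-6-bromo-2-(4-hydroxy-3-methoxyphenyl)-3-(hydroxymethyl)-2,3-dihydro-1,4-benzodioxine (trans) | COc1cc([C@H]2Oc3ccc(Br)cc3O[C@@H]2CO)ccc1O | intermediate
18 | acrylic acid | C=CC(=O)O | starting material
19 | (E)-3-[(2R,3R)-2-(4-hydroxy-3-methoxyphenyl)-3-(hydroxymethyl)-2,3-dihydro-1,4-benzodioxin-6-yl]prop-2-enoic acid | COc1cc([C@H]2Oc3ccc(/C=C/C(=O)O)cc3O[C@@H]2CO)ccc1O | target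

**Step count**

Total steps: 11. Longest linear sequence: 8 steps (from 7 through steps 4 to 11; the branch from 1 through steps 1, 2 and 6 to 11 is equally long).

**Steps most likely to fail**

Step 10. Re-ionisation of the closed ring may be too slow under acid mild enough to spare C3, so the kinetic mixture of C2 epimers would persist. Stronger or longer acid treatment would instead let the quinone methide be captured by a second arene or lose the C3 proton. The fallback sets out from 15 and comes back at 17, and it separates ring closure from equilibration. The closure is run only briefly (TsOH·H2O, MeCN, 0 °C) and accepted as a mixture of 17 and its C2 epimer (2S,3R)-6-bromo-2-(4-hydroxy-3-methoxyphenyl)-3-(hydroxymethyl)-2,3-dihydro-1,4-benzodioxine F1. The mixture is then equilibrated in a separate anionic operation (K2CO3, DMF, rt). There the guaiacyl phenoxide expels the O1 aryloxide by retro-oxa-Michael fragmentation and the phenoxide re-adds until the trans isomer 17 predominates, as is known for phenolic benzyl aryl ethers.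

Step 7. The aluminium hemiacetal may collapse before the quench and lead to over-reduction, and the α-aryloxy aldehyde may enolise during the aqueous work-up, eroding C3. The fallback sets out from 10 and comes back at 11. The ester is reduced completely with LiBH4 (THF, 0 °C) to the primary alcohol (2S)-2-[2-(allyloxy)-5-bromophenoxy]-3-[(tert-butyldiphenylsilyl)oxy]propan-1-ol F2. Dess–Martin oxidation (NaHCO3-buffered, CH2Cl2, 0 °C) then gives 11 under neutral, non-aqueous conditions, and the solution is carried directly into step 8.

Step 11. Oxidative addition into the electron-rich aryl bromide may be slow and force prolonged heating with amine base. Under those conditions the guaiacyl phenoxide can reopen the dioxane at C2, and the resulting quinone methide can lose the C3 proton. The fallback sets out from 17 and comes back at 19. Suzuki–Miyaura coupling with methyl (E)-3-(4,4,5,5-tetramethyl-1,3,2-dioxaborolan-2-yl)acrylate (Pd(dppf)Cl2, K3PO4, dioxane/H2O, 60 °C) should give methyl (E)-3-[(2R,3R)-2-(4-hydroxy-3-methoxyphenyl)-3-(hydroxymethyl)-2,3-dihydro-1,4-benzodioxin-6-yl]prop-2-enoate F3 at a lower temperature. Saponification with LiOH (THF/H2O, rt) and acidification then gives 19.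

**Further compounds**

F1 | step 10 | (2S,3R)-6-bromo-2-(4-hydroxy-3-methoxyphenyl)-3-(hydroxymethyl)-2,3-dihydro-1,4-benzodioxine (cis epimer of 17) | COc1cc([C@@H]2Oc3ccc(Br)cc3O[C@@H]2CO)ccc1O
F2 | step 7 | (2S)-2-[2-(allyloxy)-5-bromophenoxy]-3-[(tert-butyldiphenylsilyl)oxy]propan-1-ol | OC[C@H](Oc1cc(Br)ccc1OCC=C)CO[Si](c1ccccc1)(c1ccccc1)C(C)(C)C
F3 | step 11 | methyl (E)-3-[(2R,3R)-2-(4-hydroxy-3-methoxyphenyl)-3-(hydroxymethyl)-2,3-dihydro-1,4-benzodioxin-6-yl]prop-2-enoate | COc1cc([C@H]2Oc3ccc(/C=C/C(=O)OC)cc3O[C@@H]2CO)ccc1O
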